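All runs stem from a simulated flask for an exercise; noise was put on by code.

Time was the easy part, I wrote back. Product in the north-west run read level from 20.0 min, though substrate kept falling slowly, and ochre and green each had 3.0 h, far longer. You guessed that ochre would win with 4.00 times the initiator of green. No earlier run changes the initiator, so I reckoned from the charges instead.

| flask | substrate | coupling partner | initiator | radical scavenger | remark | time |
|---|---|---|---|---|---|---|
| north-west | 0.25 M | 0.25 M | 25 mM | 3.8 mM | run made earlier |  |
| ochre | 0.25 M | 0.120 M | 100 mM | 2.5 mM |  | 3.0 h |
| green | 0.25 M | 0.250 M | 25 mM | 2.5 mM |  | 3.0 h |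

north-west run (percent of the substrate charged)

| time / min | product / % | substrate / % |
|---|---|---|
| 4.00 | 0.8 | 97.5 |
| 12.0 | 41.3 | 56.3 |
| 20.0 | 83.1 | 16.8 |
| 30.0 | 80.6 | 13.7 |
| 50.0 | 83.8 | 11.5 |
| 60.0 | 83.0 | 10.9 |

(readings scatter by 1 percentage point)

- no earlier run changes the charge of initiator; that part of a forecast is a guess
- no earlier run changes the charge of radical scavenger; that part of a forecast is a guess

- the winner by amount of product, in percent of the substrate charged; "neither" if no more than 2 percentage points parts them (ochre / green / neither)
- how much product is there at the end, in percent of the substrate charged: ochre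
- how much product is there at the end, in percent of the substrate charged: green

For ochre, c(coupling partner)/c(substrate) gave 48.0%. I called that the ceiling, the share of the substrate charged that can become product when each product takes one coupling partner. For green the ceiling was 100%. But the north-west run, with green's charges of substrate and coupling partner, read 83.0% of product at its last reading. So I put green near that reading and ochre just under its ceiling. Taking that reading against ochre's ceiling set green ahead by about 35 percentage points, more than the margin.

The forecast also named green. It gave ochre 46% (40% to 48.5%) and green 87% (82% to 92%). Its green number was higher than my reading, on the ground that “less scavenger frees about 1.3 mM more initiator”.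

The simulation gave green, with ochre at 47.2% and green at 86.7%, both inside the forecast's ranges.

    first chain carrier + radical scavenger → ended chains B (k = 6.11 × 10⁷ M⁻¹ s⁻¹)
    2 second chain carrier → ended chains A (k = 6.70 × 10⁸ M⁻¹ s⁻¹)
    substrate + initiating radical → capped initiator + first chain carrier (k = 87700 M⁻¹ s⁻¹)
    initiator → 2 initiating radical (k = 1.51 × 10⁻⁴ s⁻¹)
    coupling partner + first chain carrier ⇌ product + second chain carrier (K = 7.01, k = 4550 M⁻¹ s⁻¹)
    2 coupling partner → homo dimer (k = 6.37 × 10⁻⁴ M⁻¹ s⁻¹)
    substrate + second chain carrier → by-product + first chain carrier (k = 39000 M⁻¹ s⁻¹)

Ochre ended 0.80 points under its ceiling, with coupling partner, the limiting reagent, at 0% of its charge. In ochre, the step from substrate and second chain carrier to by-product had half its turnover behind it by 2.15 min, much earlier than the capture of substrate by initiating radical, at 0.759 h.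

A neighbour, ochre with 0.072 M of coupling partner, had a ceiling of 28.8%. The simulation gave that neighbour 28.5% of product.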